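The cis-fused hydroazulene (azulene numbering: C1 carries the angelate, C4 the aroyloxy group) is cut twice across the seven-membered ring, at C4–C5 and at the ring-fusion bond C3a–C8a. C5–C6(=C7)–C8–C8a then becomes an isopropenylcyclopropane and C3a–C4 an E-alkenylboronate, joined in a rhodium-catalysed intramolecular [5+2] cycloaddition. The step exploits the C6=C7 double bond lying one carbon away from quaternary C8a, the trace of an opened vinylcyclopropane. In one operation it closes both rings, carries the cyclopropane stereocentre into C8a and turns alkene geometry into the C3a/C4 pair; C–B later becomes C–O. The precursor is an acyclic 1,3-diol with the cyclopropane at one end and the alkenylboronate at the other.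

Key step: step 8

Remark on the chemistry: the target is read from its SMILES as the cis-fused (1S,3S,3aR,4R,8aR) isomer (H-3a, CH3-8a, the C4 oxygen and the isopropyl group on one face; the C1 and C3 oxygens on the other). The azulene atom numbers are also used for the corresponding carbons of the acyclic intermediates.

Step 1
Reactants: 1 prop-2-yn-1-ol
Product: 3 (Z)-3-iodo-2-methylprop-2-en-1-ol, via cyclic alkenylmagnesium alkoxide 2 (not isolated)
Conditions: MeMgBr (2.5 equiv), CuI (10 mol%), THF, −10 to 23 °C; then I2, THF, −10 °C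
Reagents that add atoms: methylmagnesium bromide, C[Mg]Br; iodine, II
Why: Copper-catalysed anti-carbomagnesiation of the propargylic alkoxide puts the methyl group on the internal carbon and magnesium on the terminal carbon in a five-membered chelate, and iodinolysis with retention fixes the Z double bond.

Step 2
Reactants: 3 (Z)-3-iodo-2-methylprop-2-en-1-ol; 4 2-isopropenyl-4,4,5,5-tetramethyl-1,3,2-dioxaborolane
Product: 5 (Z)-2,4-dimethylpenta-2,4-dien-1-ol
Conditions: PdCl2(dppf) (5 mol%), K3PO4, THF/H2O, 45 °C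
Reagents that add atoms: none
Why: Suzuki–Miyaura coupling, which keeps the Z geometry of the alkenyl iodide; no stereocentre is formed.

Step 3
Reactants: 5 (Z)-2,4-dimethylpenta-2,4-dien-1-ol
Product: 6 [(1R,2R)-1-methyl-2-(prop-1-en-2-yl)cyclopropyl]methanol
Conditions: Et2Zn, CH2I2, DME, (4S,5S)-2-butyl-N,N,N',N'-tetramethyl-1,3,2-dioxaborolane-4,5-dicarboxamide (1.2 equiv), CH2Cl2, −10 to 23 °C; aq. NaOH work-up
Reagents that add atoms: diiodomethane, ICI
Why: Dioxaborolane-mediated asymmetric Simmons–Smith cyclopropanation (Charette cyclopropanation): the zinc alkoxide bound to the chiral boronate should deliver CH2 to one face of the allylic double bond only (the isopropenyl group is not directed and stays), the Z geometry gives the cis relation of CH2OH and isopropenyl, and the (4S,5S) reagent is the antipode that the established facial model assigns to the (1R,2R) product.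

Step 4
Reactants: 6 [(1R,2R)-1-methyl-2-(prop-1-en-2-yl)cyclopropyl]methanol
Product: 7 (1R,2R)-1-methyl-2-(prop-1-en-2-yl)cyclopropane-1-carbaldehyde
Conditions: Pr4N[RuO4] (5 mol%), N-methylmorpholine N-oxide, 4 Å sieves, CH2Cl2, 23 °C; used as a solution (volatile)
Reagents that add atoms: none
Why: Ley–Griffith oxidation of the primary alcohol under neutral conditions; the aldehyde has no α-hydrogen, so the quaternary stereocentre cannot epimerise.

Step 5
Reactants: 7 (1R,2R)-1-methyl-2-(prop-1-en-2-yl)cyclopropane-1-carbaldehyde; 8 4-(trimethylsilyl)but-3-yn-2-one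
Product: 10 (5S)-5-hydroxy-5-[(1R,2R)-1-methyl-2-(prop-1-en-2-yl)cyclopropyl]-1-(trimethylsilyl)pent-1-yn-3-one, via lithium enolate of the ynone 9 (not isolated)
Conditions: LiN(i-Pr)2, THF, −78 °C; then 7, −78 °C; aq. NH4Cl
Reagents that add atoms: none
Why: Aldol addition of the kinetic lithium enolate of the methyl ynone: the aldehyde should react from its bisected conformer with C=O eclipsing the ring–methyl bond, where the cis-isopropenyl group shields the π-face on its side, so that attack from the ring-CH2 side (Si face) sets C1 as S by 1,2-induction.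

Step 6
Reactants: 10 (5S)-5-hydroxy-5-[(1R,2R)-1-methyl-2-(prop-1-en-2-yl)cyclopropyl]-1-(trimethylsilyl)pent-1-yn-3-one
Product: 12 (3S,5S)-5-[(1R,2R)-1-methyl-2-(prop-1-en-2-yl)cyclopropyl]-3-(propan-2-yl)pent-1-yne-3,5-diol, via silylalkyne diol 11 (not isolated)
Conditions: i-PrMgCl (3.5 equiv), LaCl3·2LiCl (1.1 equiv), THF, −78 to −40 °C; aq. NH4Cl; then K2CO3, MeOH, 23 °C
Reagents that add atoms: isopropylmagnesium chloride, CC(C)[Mg]Cl
Why: 1,3-Chelation-controlled 1,2-addition of the isopropyl Grignard reagent, with LaCl3·2LiCl suppressing β-hydride reduction and enolisation: the C1 alkoxide and the ketone oxygen form a six-membered chelate with the cyclopropyl group equatorial and the nucleophile enters axially, which should set C3 as S (the two oxygens syn along the chain C8a–C1–C2–C3–C3a), after which K2CO3 in methanol cleaves the alkyne C–Si bond.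

Step 7
Reactants: 12 (3S,5S)-5-[(1R,2R)-1-methyl-2-(prop-1-en-2-yl)cyclopropyl]-3-(propan-2-yl)pent-1-yne-3,5-diol
Product: 13 (1S,3S,4E)-1-[(1R,2R)-1-methyl-2-(prop-1-en-2-yl)cyclopropyl]-3-(propan-2-yl)-5-(4,4,5,5-tetramethyl-1,3,2-dioxaborolan-2-yl)pent-4-ene-1,3-diol
Conditions: B2pin2 (1.1 equiv), CuCl (5 mol%), Xantphos (5 mol%), NaOt-Bu (10 mol%), MeOH (2 equiv), THF, 23 °C
Reagents that add atoms: bis(pinacolato)diboron, CC1(C)OB(OC1(C)C)B1OC(C)(C)C(C)(C)O1
Why: Copper-catalysed formal hydroboration (syn borylcupration of the terminal alkyne, then protonolysis by methanol with retention) puts boron on the unhindered terminal carbon and should give the E-alkenylboronate only, and it tolerates the free hydroxyl groups and the isopropenylcyclopropane; no stereocentre is formed.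

Step 8
Reactants: 13 (1S,3S,4E)-1-[(1R,2R)-1-methyl-2-(prop-1-en-2-yl)cyclopropyl]-3-(propan-2-yl)-5-(4,4,5,5-tetramethyl-1,3,2-dioxaborolan-2-yl)pent-4-ene-1,3-diol
Product: 14 (1S,3S,3aS,4R,8aR)-6,8a-dimethyl-3-(propan-2-yl)-4-(4,4,5,5-tetramethyl-1,3,2-dioxaborolan-2-yl)-1,2,3,3a,4,5,8,8a-octahydroazulene-1,3-diol
Conditions: [Rh(CO)2Cl]2 (5 mol%), toluene (0.02 M), 90 °C
Reagents that add atoms: none
Why: Monovalent rhodium binds the isopropenyl group and inserts into the adjoining C7–C8a cyclopropane bond with retention at C8a to give a σ-alkyl π-allyl trivalent rhodacycle; the tethered alkenylboronate then inserts syn into the Rh–C8a bond (bond C3a–C8a), and reductive elimination at the far allyl terminus forms C4–C5 and leaves the C6=C7 double bond. The closest known reaction is the rhodium-catalysed intramolecular [5+2] cycloaddition of cis-2-ene-vinylcyclopropanes (alkene tethered to the ring carbon cis to the vinyl group), which gives cis-fused bicyclo[5.3.0]decenes. The cyclopentane closes by 5-exo-trig migratory insertion and the cycloheptene by C–C reductive elimination from the eight-membered allyl rhodacycle, the [5+2] mode. C8a keeps the configuration of the cyclopropane carbon set in step 3, C3a follows from the cis ring fusion that the three-atom tether enforces in the insertion, and C4 follows from suprafacial addition across the E double bond, which puts H on C3a and boron on C4 on the same face. The step needs the [5+2] over the [3+2] reductive elimination and insertion over β-hydride loss: the cis relation of tether and isopropenyl group on the cyclopropane directs the allyl terminus to C4, the boryl group polarises the alkene so that carbon goes to C3a and rhodium to the boron-bearing carbon, and the fully substituted C3 holds the chain in the reactive fold.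

Step 9
Reactants: 14 (1S,3S,3aS,4R,8aR)-6,8a-dimethyl-3-(propan-2-yl)-4-(4,4,5,5-tetramethyl-1,3,2-dioxaborolan-2-yl)-1,2,3,3a,4,5,8,8a-octahydroazulene-1,3-diol; 15 angelic acid [(2Z)-2-methylbut-2-enoic acid]
Product: 17 (1S,3S,3aS,4R,8aR)-3-hydroxy-6,8a-dimethyl-3-(propan-2-yl)-4-(4,4,5,5-tetramethyl-1,3,2-dioxaborolan-2-yl)-1,2,3,3a,4,5,8,8a-octahydroazulen-1-yl (2Z)-2-methylbut-2-enoate, via angelic 2,4,6-trichlorobenzoic anhydride 16 (not isolated)
Conditions: 15, 2,4,6-Cl3C6H2COCl, Et3N, toluene, 23 °C; then 14, toluene, 75 °C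
Reagents that add atoms: none
Why: Yamaguchi esterification through the mixed anhydride should acylate the only free secondary hydroxyl (C3–OH is tertiary and C4 is still masked as its C–B bond), and the absence of a nucleophilic catalyst keeps the Z geometry of the angelate.

Step 10
Reactants: 17 the 1-O-angelate boronate of step 9
Product: 19 (1S,3S,3aR,4R,8aR)-3,4-dihydroxy-6,8a-dimethyl-3-(propan-2-yl)-1,2,3,3a,4,5,8,8a-octahydroazulen-1-yl (2Z)-2-methylbut-2-enoate, via C4 borate ester 18 (not isolated)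
Conditions: NaBO3·4H2O, THF/H2O (1:1), 23 °C
Reagents that add atoms: sodium perborate, [Na+].[Na+].O[B-]1(O)OO[B-](O)(O)OO1
Why: Oxidation of the secondary alkylboronate: hydroperoxide adds to boron and C4 migrates from boron to oxygen with retention, so the C4–O bond takes the configuration set in step 8, while the angelate and both alkenes should be inert to perborate.

Step 11
Reactants: 19 (1S,3S,3aR,4R,8aR)-3,4-dihydroxy-6,8a-dimethyl-3-(propan-2-yl)-1,2,3,3a,4,5,8,8a-octahydroazulen-1-yl (2Z)-2-methylbut-2-enoate; 20 3,4,5-trimethoxybenzoyl chloride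
Product: 21 (1S,3S,3aR,4R,8aR)-3-hydroxy-6,8a-dimethyl-3-(propan-2-yl)-4-[(3,4,5-trimethoxybenzoyl)oxy]-1,2,3,3a,4,5,8,8a-octahydroazulen-1-yl (2Z)-2-methylbut-2-enoate (CNP0112256.1)
Conditions: 20, Et3N, DMAP, CH2Cl2, 0 to 23 °C
Reagents that add atoms: none
Why: DMAP-catalysed acylation (nucleophilic acyl transfer) of the only secondary hydroxyl at C4; the tertiary C3–OH should not react and no stereocentre changes.

Compound list
1 | prop-2-yn-1-ol | C#CCO | starting material
2 | cyclic alkenylmagnesium alkoxide (4-methyl-2,5-dihydro-1,2-oxamagnesole) | CC1=C[Mg]OC1 | intermediate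
3 | (Z)-3-iodo-2-methylprop-2-en-1-ol | OC/C(C)=C\I | intermediate
4 | 2-isopropenyl-4,4,5,5-tetramethyl-1,3,2-dioxaborolane | CC(=C)B1OC(C)(C)C(C)(C)O1 | starting material
5 | (Z)-2,4-dimethylpenta-2,4-dien-1-ol | OC/C(C)=C\C(C)=C | intermediate
6 | [(1R,2R)-1-methyl-2-(prop-1-en-2-yl)cyclopropyl]methanol | OC[C@]1(C)C[C@@H]1C(C)=C | intermediate
7 | (1R,2R)-1-methyl-2-(prop-1-en-2-yl)cyclopropane-1-carbaldehyde | O=C[C@]1(C)C[C@@H]1C(C)=C | intermediate
8 | 4-(trimethylsilyl)but-3-yn-2-one | CC(=O)C#C[Si](C)(C)C | starting material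
9 | lithium 4-(trimethylsilyl)but-1-en-3-yn-2-olate (enolate of 8) | C=C(O[Li])C#C[Si](C)(C)C | intermediate
10 | (5S)-5-hydroxy-5-[(1R,2R)-1-methyl-2-(prop-1-en-2-yl)cyclopropyl]-1-(trimethylsilyl)pent-1-yn-3-one | C[Si](C)(C)C#CC(=O)C[C@H](O)[C@]1(C)C[C@@H]1C(C)=C | intermediate
11 | (3S,5S)-5-[(1R,2R)-1-methyl-2-(prop-1-en-2-yl)cyclopropyl]-3-(propan-2-yl)-1-(trimethylsilyl)pent-1-yne-3,5-diol | C[Si](C)(C)C#C[C@@](O)(C(C)C)C[C@H](O)[C@]1(C)C[C@@H]1C(C)=C | intermediate
12 | (3S,5S)-5-[(1R,2R)-1-methyl-2-(prop-1-en-2-yl)cyclopropyl]-3-(propan-2-yl)pent-1-yne-3,5-diol | C#C[C@@](O)(C(C)C)C[C@H](O)[C@]1(C)C[C@@H]1C(C)=C | intermediate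
13 | (1S,3S,4E)-1-[(1R,2R)-1-methyl-2-(prop-1-en-2-yl)cyclopropyl]-3-(propan-2-yl)-5-(4,4,5,5-tetramethyl-1,3,2-dioxaborolan-2-yl)pent-4-ene-1,3-diol | CC(C)[C@](O)(/C=C/B1OC(C)(C)C(C)(C)O1)C[C@H](O)[C@]2(C)C[C@@H]2C(C)=C | intermediate
14 | (1S,3S,3aS,4R,8aR)-6,8a-dimethyl-3-(propan-2-yl)-4-(4,4,5,5-tetramethyl-1,3,2-dioxaborolan-2-yl)-1,2,3,3a,4,5,8,8a-octahydroazulene-1,3-diol | O[C@H]1C[C@](O)(C(C)C)[C@H]2[C@H](B3OC(C)(C)C(C)(C)O3)CC(C)=CC[C@@]12C | intermediate
15 | angelic acid, (2Z)-2-methylbut-2-enoic acid | C/C=C(/C)C(=O)O | starting material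
16 | angelic 2,4,6-trichlorobenzoic anhydride | C/C=C(/C)C(=O)OC(=O)c1c(Cl)cc(Cl)cc1Cl | intermediate
17 | (1S,3S,3aS,4R,8aR)-3-hydroxy-6,8a-dimethyl-3-(propan-2-yl)-4-(4,4,5,5-tetramethyl-1,3,2-dioxaborolan-2-yl)-1,2,3,3a,4,5,8,8a-octahydroazulen-1-yl (2Z)-2-methylbut-2-enoate | C/C=C(/C)C(=O)O[C@H]1C[C@](O)(C(C)C)[C@H]2[C@H](B3OC(C)(C)C(C)(C)O3)CC(C)=CC[C@@]12C | intermediate
18 | C4 borate ester of 19 (C4–O–B pinacolate) | C/C=C(/C)C(=O)O[C@H]1C[C@](O)(C(C)C)[C@H]2[C@H](OB3OC(C)(C)C(C)(C)O3)CC(C)=CC[C@@]12C | intermediate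
19 | (1S,3S,3aR,4R,8aR)-3,4-dihydroxy-6,8a-dimethyl-3-(propan-2-yl)-1,2,3,3a,4,5,8,8a-octahydroazulen-1-yl (2Z)-2-methylbut-2-enoate | C/C=C(/C)C(=O)O[C@H]1C[C@](O)(C(C)C)[C@H]2[C@H](O)CC(C)=CC[C@@]12C | intermediate
20 | 3,4,5-trimethoxybenzoyl chloride | COc1cc(C(=O)Cl)cc(OC)c1OC | starting material
21 | (1S,3S,3aR,4R,8aR)-3-hydroxy-6,8a-dimethyl-3-(propan-2-yl)-4-[(3,4,5-trimethoxybenzoyl)oxy]-1,2,3,3a,4,5,8,8a-octahydroazulen-1-yl (2Z)-2-methylbut-2-enoate | C/C=C(/C)C(=O)O[C@H]1C[C@](O)(C(C)C)[C@H]2[C@H](OC(=O)c3cc(OC)c(OC)c(OC)c3)CC(C)=CC[C@@]12C | target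

Total step count: 11. Longest linear sequence: 11 steps (1 to 21; compounds 4, 8, 15 and 20 are bought).

Steps most likely to fail

Step 8. The 1,2-disubstituted alkenylboronate, flanked by the fully substituted C3, may insert too slowly into the Rh–C8a bond, so that the rhodacycle collapses by β-hydride loss to ring-opened dienes, or the reductive elimination may take the [3+2] course to a bicyclo[3.3.0]octane. The fallback sets out from 12 and comes back at 19; it uses an alkyne, the more reactive two-carbon partner for vinylcyclopropanes under rhodium catalysis, and sets C3a and C4 after ring closure. The terminal alkyne of 12 is C-borylated (n-BuLi, then i-PrOBpin, then HCl in Et2O) to the alkynylboronate diol F1. [Rh(CO)2Cl]2 in toluene should convert it by [5+2] cycloaddition into the bicyclic alkenylboronate diene diol F2. NaBO3 oxidises the C–B bond to the enol, which should settle as the cis-fused hydroxy ketone F3 (C3a under thermodynamic control, with C4 anti to the isopropyl group). Yamaguchi angeloylation as in step 9 gives the keto angelate F4. Evans–Saksena reduction with Me4NBH(OAc)3, hydride delivered from the C3-bound borohydride on the face of the tertiary hydroxyl, should give 19.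

Step 6. Facial control in the chelate may be poor, and β-hydride reduction or retro-aldol cleavage may compete with addition. The fallback sets out from 10 and comes back at 12, and replaces substrate control by reagent control. TBSOTf and 2,6-lutidine give the silyl ether F5. Noyori transfer hydrogenation with RuCl[(R,R)-TsDPEN](p-cymene) and HCO2H/Et3N gives the (3R)-propargylic alcohol F6, and N,N-diisopropylcarbamoyl chloride gives the carbamate F7. Lithiation–borylation (s-BuLi and TMEDA added in the presence of isopropyl-Bpin, Et2O, −78 °C, then warming) gives the tertiary boronic ester F8 stereospecifically (boron takes the place of hydrogen, isopropyl displaces the carbamate with inversion). NaBO3 gives the tertiary alcohol F9, and Bu4NF removes both silyl groups to give 12.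

Step 5. Facial selectivity at the aldehyde may be low if both bisected conformers react, and the aldolate may revert or cyclise onto the ynone. The fallback sets out from 8 (with 7) and comes back at 10, and moves the stereocontrol from the aldehyde to a catalyst. Compound 8 is converted with Me3SiOTf and Et3N into its silyl enol ether F10. A Mukaiyama aldol addition to 7 under a chiral Lewis acid made from Ti(Oi-Pr)4 and BINOL (the antipode that reinforces Si-face attack) gives the O-silyl aldol F11, which loses the silyl group on mild acidic work-up to give 10.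

Further compounds
F1 | step 8 | (3S,5S)-5-[(1R,2R)-1-methyl-2-(prop-1-en-2-yl)cyclopropyl]-3-(propan-2-yl)-1-(4,4,5,5-tetramethyl-1,3,2-dioxaborolan-2-yl)pent-1-yne-3,5-diol | CC(C)[C@](O)(C#CB1OC(C)(C)C(C)(C)O1)C[C@H](O)[C@]2(C)C[C@@H]2C(C)=C
F2 | step 8 | (1S,3S,8aR)-6,8a-dimethyl-3-(propan-2-yl)-4-(4,4,5,5-tetramethyl-1,3,2-dioxaborolan-2-yl)-1,2,3,5,8,8a-hexahydroazulene-1,3-diol | O[C@H]1C[C@](O)(C(C)C)C2=C(B3OC(C)(C)C(C)(C)O3)CC(C)=CC[C@@]12C
F3 | step 8 | (1S,3S,3aS,8aR)-1,3-dihydroxy-6,8a-dimethyl-3-(propan-2-yl)-1,2,3,3a,8,8a-hexahydroazulen-4(5H)-one | O[C@H]1C[C@](O)(C(C)C)[C@H]2C(=O)CC(C)=CC[C@@]12C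
F4 | step 8 | (1S,3S,3aS,8aR)-3-hydroxy-6,8a-dimethyl-4-oxo-3-(propan-2-yl)-1,2,3,3a,4,5,8,8a-octahydroazulen-1-yl (2Z)-2-methylbut-2-enoate | C/C=C(/C)C(=O)O[C@H]1C[C@](O)(C(C)C)[C@H]2C(=O)CC(C)=CC[C@@]12C
F5 | step 6 | (5S)-5-[(tert-butyldimethylsilyl)oxy]-5-[(1R,2R)-1-methyl-2-(prop-1-en-2-yl)cyclopropyl]-1-(trimethylsilyl)pent-1-yn-3-one | C[Si](C)(C)C#CC(=O)C[C@H](O[Si](C)(C)C(C)(C)C)[C@]1(C)C[C@@H]1C(C)=C
F6 | step 6 | (3R,5S)-5-[(tert-butyldimethylsilyl)oxy]-5-[(1R,2R)-1-methyl-2-(prop-1-en-2-yl)cyclopropyl]-1-(trimethylsilyl)pent-1-yn-3-ol | C[Si](C)(C)C#C[C@H](O)C[C@H](O[Si](C)(C)C(C)(C)C)[C@]1(C)C[C@@H]1C(C)=C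
F7 | step 6 | N,N-diisopropylcarbamate of F6 | C[Si](C)(C)C#C[C@H](OC(=O)N(C(C)C)C(C)C)C[C@H](O[Si](C)(C)C(C)(C)C)[C@]1(C)C[C@@H]1C(C)=C
F8 | step 6 | tertiary propargylic pinacol boronic ester (boron and isopropyl on C3) | C[Si](C)(C)C#C[C@@](B2OC(C)(C)C(C)(C)O2)(C(C)C)C[C@H](O[Si](C)(C)C(C)(C)C)[C@]1(C)C[C@@H]1C(C)=C
F9 | step 6 | 5-O-tert-butyldimethylsilyl ether of 11 | C[Si](C)(C)C#C[C@@](O)(C(C)C)C[C@H](O[Si](C)(C)C(C)(C)C)[C@]1(C)C[C@@H]1C(C)=C
F10 | step 5 | trimethyl{[4-(trimethylsilyl)but-1-en-3-yn-2-yl]oxy}silane | C=C(O[Si](C)(C)C)C#C[Si](C)(C)C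
F11 | step 5 | 5-O-trimethylsilyl ether of 10 | C[Si](C)(C)C#CC(=O)C[C@H](O[Si](C)(C)C)[C@]1(C)C[C@@H]1C(C)=C
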